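**Plan**
1. Retrosynthesis (eudesmane numbering): cut the C6–O ester bond, place a helper OH on C2, then cut C2–C3 and C5–C10 together (two consecutive ene reactions), then C5–C6 (alkenylzinc plus aldehyde), C1=C10 (olefination) and C7–C8 (Michael addition).
2. Enabling feature: ring A carries the exocyclic methylene C4=C15 between the allylic carbons C3 and C5, the retron of two ene reactions of one 2-methylprop-1-enyl group (C3, C15, C4, C5); its partner C10–C1–C2 is a β-methyl enal, a conjugate enophile at C10 and then a carbonyl enophile at C2.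
3. Forward: 3-methylbutanal and but-3-en-2-one give the C6–C10 chain, the C5/C4 and C1/C2 units are added, and Me2AlCl then closes ring B (C5–C10) and ring A (C2–C3) of the acyclic dienal in one operation.
4. Stereochemistry: C7 by enamine catalysis, C6 by a ligand-controlled alkenylzinc addition, C5 and C10 relayed from C6 and C7 in the chair closure of ring B, which also fixes the trans ring fusion.
5. Helpers: the aldehyde oxygen ends as C2–OH and is removed by radical deoxygenation; a TBS group masks O6 and an acetate masks the phenol.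

Key step: step 6

Remark: atoms are numbered as in eudesmane (ring A: C1–C5 and C10; ring B: C5–C10; C14 is the methyl on C10, C15 the methylene on C4); the carbinol centre created at C2 in the key step is expected as an epimer mixture, is written without configuration and disappears two steps later.

Step 1
Reactants: 1 3-methylbutanal; 2 but-3-en-2-one
Product: 3 (2S)-5-oxo-2-(propan-2-yl)hexanal
Conditions: (S)-2-[methoxy(diphenyl)methyl]pyrrolidine (5 mol %), ethyl 3,4-dihydroxybenzoate (20 mol %), neat, 4 °C
Reagents that add atoms: none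
Why: Enamine-catalysed Michael addition: the E-enamine of 1 is shielded on one face by the methoxy(diphenyl)methyl group of the (S)-catalyst, so 2 (activated by hydrogen bonding to the catechol) adds to the open face and sets C7 as S.

Step 2
Reactants: 3; 4 (2-methylprop-1-en-1-yl)magnesium bromide (THF solution)
Product: 6 (5S,6S)-6-hydroxy-8-methyl-5-(propan-2-yl)non-7-en-2-one, via bis(2-methylprop-1-en-1-yl)zinc 5 (not isolated)
Conditions: 4 (2.4 equiv), ZnCl2 (1.2 equiv), THF, 0 °C; 1,4-dioxane, filtration; (2R)-(+)-3-exo-morpholinoisoborneol (10 mol %), toluene, then 3, −20 → 0 °C; H2O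
Reagents that add atoms: none
Why: Amino-alcohol-catalysed 1,2-addition of a dialkenylzinc to an aldehyde: the organozinc leaves the methyl ketone alone, and the (+)-ligand, whose enantiomer directs addition to the Si face of aldehydes, should deliver the alkenyl group to the Re face and so set C6 as S under catalyst control over the weak Felkin–Anh bias of C7.

Step 3
Reactants: 6
Product: 7 (5S,6S)-6-[(tert-butyldimethylsilyl)oxy]-8-methyl-5-(propan-2-yl)non-7-en-2-one
Conditions: TBSOTf, 2,6-lutidine, CH2Cl2, −78 °C
Reagents that add atoms: tert-butyldimethylsilyl trifluoromethanesulfonate, CC(C)(C)[Si](C)(C)OS(=O)(=O)C(F)(F)F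
Why: Silylation of a hindered secondary allylic alcohol with a silyl triflate and a hindered base is fast at −78 °C, leaves the ketone untouched, draws any cyclic hemiketal through the open hydroxy ketone, and changes no stereocentre.

Step 4
Reactants: 7; 8 diethyl {2-[methoxy(methyl)amino]-2-oxoethyl}phosphonate
Product: 10 (2E,6S,7S)-7-[(tert-butyldimethylsilyl)oxy]-N-methoxy-N,3,9-trimethyl-6-(propan-2-yl)deca-2,8-dienamide, via sodium phosphonate carbanion 9 (not isolated)
Conditions: 8, NaH, THF, 0 °C; then 7, 0 → 50 °C
Reagents that add atoms: none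
Why: Horner–Wadsworth–Emmons olefination of a methyl ketone with a stabilised phosphonate carbanion gives mainly the E trisubstituted alkene (amide carbonyl trans to the long chain), the minor Z isomer is removed by chromatography, and C6 and C7 are not epimerisable in 7.

Step 5
Reactants: 10
Product: 11 (2E,6S,7S)-7-[(tert-butyldimethylsilyl)oxy]-3,9-dimethyl-6-(propan-2-yl)deca-2,8-dienal
Conditions: i-Bu2AlH (1.3 equiv), THF, −78 °C; aq. potassium sodium tartrate
Reagents that add atoms: none
Why: Hydride reduction of an N-methoxy-N-methyl amide stops at the aldehyde because the chelated tetrahedral aluminate survives until work-up, and the silyl ether and both alkenes are inert to i-Bu2AlH at −78 °C.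

Step 6
Reactants: 11
Product: 13 (4aS,5S,6S,8aS)-5-[(tert-butyldimethylsilyl)oxy]-8a-methyl-4-methylidene-6-(propan-2-yl)decahydronaphthalen-2-ol (C2 epimers), via ring-B aldehyde 12 (not isolated)
Conditions: Me2AlCl (2.2 equiv), CH2Cl2 (0.02 M), −78 → 0 °C; aq. NaHCO3
Reagents that add atoms: none
Why: Proposed new method: Me2AlCl bound to the aldehyde oxygen of 11 makes C10 of the β-methyl enal an acceptor with tertiary-cation character, C5 of the 2-methylprop-1-enyl group attacks it through a six-membered chair (ring B, 6-exo-trig, both π bonds exocyclic to the forming ring), and the C4 cation/aluminium enolate pair collapses by transfer of a methyl hydrogen to C1, a conjugate ene reaction that returns the Al-bound aldehyde 12 with an isopropenyl group on C5; 12 then closes ring A by a type 2 carbonyl-ene reaction (C3 onto C2, six-membered, the C15 hydrogen passes to oxygen), which leaves the C4=C15 exocyclic methylene. The closest known reaction types are the alkylaluminium-halide-promoted sequential ene annulation of enals and enones with alkenes, the RAlCl2-induced cyclisation of β,β-disubstituted dienones through the same zwitterion, and the Me2AlCl-promoted type 2 carbonyl-ene closure to 3-methylenecyclohexanols; new is their union in one flask on a β,β-disubstituted enal, so that the first ene step builds the quaternary C10. C5 is controlled by C6 through allylic 1,3-strain: the C6–H bond eclipses the C5=C4 bond because of the cis methyl group on C4, the tether brings C10 to the face anti to the silyloxy group, and H5 therefore ends up anti to H6. C10 is controlled by the chair in which the silyloxy group on C6, the isopropyl group on C7 and the long Al-bound enal arm are equatorial and only the methyl group is axial, which places the isopropenyl and CH2CHO arms trans and so leads to the trans-fused decalin with the angular methyl cis to the isopropyl group. The step needs proton loss from a methyl group to win over 1,2-hydride shift, C- or O-closure of the zwitterion and ionisation of the allylic silyl ether; this should be secured by the methyl C–H bonds being the only ones aligned with the empty p orbital at C4 (H5 lies in its nodal plane), by the enolate carbon lying one six-membered array away from these hydrogens, and by the weak basicity of the bulky silyl ether towards the mild Lewis acid. The C2 carbinol centre is formed without control and is removed in steps 7 and 8.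

Step 7
Reactants: 13
Product: 14 O-[(4aS,5S,6S,8aS)-5-[(tert-butyldimethylsilyl)oxy]-8a-methyl-4-methylidene-6-(propan-2-yl)decahydronaphthalen-2-yl] 1H-imidazole-1-carbothioate (C2 epimers)
Conditions: 1,1'-thiocarbonyldiimidazole, 4-(dimethylamino)pyridine (cat.), 1,2-dichloroethane, 70 °C
Reagents that add atoms: 1,1'-thiocarbonyldiimidazole, S=C(n1ccnc1)n1ccnc1
Why: Thioacylation of the secondary C2 alcohol, the only free hydroxyl group, with the thiocarbonyl transfer reagent gives the radical precursor for a Barton–McCombie deoxygenation without touching a stereocentre that is kept.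

Step 8
Reactants: 14
Product: 15 tert-butyldimethyl{[(1S,2S,4aR,8aS)-4a-methyl-8-methylidene-2-(propan-2-yl)decahydronaphthalen-1-yl]oxy}silane
Conditions: Bu3SnH, azobis(isobutyronitrile) (cat.), toluene, 100 °C
Reagents that add atoms: none
Why: Barton–McCombie deoxygenation: Bu3Sn radical adds to the C=S group, the secondary C2 radical is released and is reduced by Bu3SnH faster than this homoallyl radical can rearrange through a cyclopropylcarbinyl radical, so the exocyclic alkene and all four stereocentres stay as they are.

Step 9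
Reactants: 15
Product: 16 (1S,2S,4aR,8aS)-4a-methyl-8-methylidene-2-(propan-2-yl)decahydronaphthalen-1-ol (junenol)
Conditions: Bu4NF, THF, 50 °C
Reagents that add atoms: none
Why: Fluoride-induced cleavage of the Si–O bond frees the hindered C6 alcohol on gentle warming, and the isolated 1,1-disubstituted alkene is not affected.

Step 10
Reactants: 16; 17 (2E)-3-[4-(acetyloxy)phenyl]prop-2-enoic acid
Product: 19 (1S,2S,4aR,8aS)-4a-methyl-8-methylidene-2-(propan-2-yl)decahydronaphthalen-1-yl (2E)-3-[4-(acetyloxy)phenyl]prop-2-enoate, via mixed anhydride 18 (not isolated)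
Conditions: 17, 2,4,6-trichlorobenzoyl chloride, Et3N, toluene, rt; then 16, 4-(dimethylamino)pyridine, 60 °C
Reagents that add atoms: none
Why: Yamaguchi esterification: 4-(dimethylamino)pyridine attacks the less hindered cinnamoyl carbonyl of the mixed anhydride and the acylpyridinium ion acylates the hindered equatorial C6 alcohol with retention at C6, while the phenol stays masked as its acetate and the E alkene of the acid is kept.

Step 11
Reactants: 19
Product: 20 (1S,2S,4aR,8aS)-4a-methyl-8-methylidene-2-(propan-2-yl)decahydronaphthalen-1-yl (2E)-3-(4-hydroxyphenyl)prop-2-enoate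
Conditions: pyrrolidine (3 equiv), CH2Cl2, 0 °C → rt
Reagents that add atoms: none
Why: Aminolysis of an aryl acetate, an activated ester, by pyrrolidine is much faster than attack on the hindered secondary alkyl cinnamate or conjugate addition to it, so only the phenol is set free.

**Compound list**
1 | 3-methylbutanal | CC(C)CC=O | starting material
2 | but-3-en-2-one | CC(=O)C=C | starting material
3 | (2S)-5-oxo-2-(propan-2-yl)hexanal | CC(=O)CC[C@@H](C(C)C)C=O | intermediate
4 | (2-methylprop-1-en-1-yl)magnesium bromide | CC(C)=C[Mg]Br | starting material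
5 | bis(2-methylprop-1-en-1-yl)zinc, formed in the flask | CC(C)=C[Zn]C=C(C)C | intermediate
6 | (5S,6S)-6-hydroxy-8-methyl-5-(propan-2-yl)non-7-en-2-one | CC(=O)CC[C@@H](C(C)C)[C@H](O)C=C(C)C | intermediate
7 | (5S,6S)-6-[(tert-butyldimethylsilyl)oxy]-8-methyl-5-(propan-2-yl)non-7-en-2-one | CC(=O)CC[C@@H](C(C)C)[C@H](O[Si](C)(C)C(C)(C)C)C=C(C)C | intermediate
8 | diethyl {2-[methoxy(methyl)amino]-2-oxoethyl}phosphonate | CCOP(=O)(CC(=O)N(C)OC)OCC | starting material
9 | sodium salt of the carbanion of 8, formed in the flask | CCOP(=O)([CH-]C(=O)N(C)OC)OCC.[Na+] | intermediate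
10 | (2E,6S,7S)-7-[(tert-butyldimethylsilyl)oxy]-N-methoxy-N,3,9-trimethyl-6-(propan-2-yl)deca-2,8-dienamide | CON(C)C(=O)/C=C(\C)CC[C@@H](C(C)C)[C@H](O[Si](C)(C)C(C)(C)C)C=C(C)C | intermediate
11 | (2E,6S,7S)-7-[(tert-butyldimethylsilyl)oxy]-3,9-dimethyl-6-(propan-2-yl)deca-2,8-dienal | O=C/C=C(\C)CC[C@@H](C(C)C)[C@H](O[Si](C)(C)C(C)(C)C)C=C(C)C | intermediate
12 | 2-[(1S,2S,3S,4S)-3-[(tert-butyldimethylsilyl)oxy]-1-methyl-4-(propan-2-yl)-2-(prop-1-en-2-yl)cyclohexyl]acetaldehyde, formed in the flask | O=CC[C@]1(C)CC[C@@H](C(C)C)[C@H](O[Si](C)(C)C(C)(C)C)[C@H]1C(C)=C | intermediate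
13 | (4aS,5S,6S,8aS)-5-[(tert-butyldimethylsilyl)oxy]-8a-methyl-4-methylidene-6-(propan-2-yl)decahydronaphthalen-2-ol, C2 epimers | C=C1CC(O)C[C@]2(C)CC[C@@H](C(C)C)[C@H](O[Si](C)(C)C(C)(C)C)[C@@H]12 | intermediate
14 | O-[(4aS,5S,6S,8aS)-5-[(tert-butyldimethylsilyl)oxy]-8a-methyl-4-methylidene-6-(propan-2-yl)decahydronaphthalen-2-yl] 1H-imidazole-1-carbothioate, C2 epimers | C=C1CC(OC(=S)n3ccnc3)C[C@]2(C)CC[C@@H](C(C)C)[C@H](O[Si](C)(C)C(C)(C)C)[C@@H]12 | intermediate
15 | tert-butyldimethyl{[(1S,2S,4aR,8aS)-4a-methyl-8-methylidene-2-(propan-2-yl)decahydronaphthalen-1-yl]oxy}silane | C=C1CCC[C@]2(C)CC[C@@H](C(C)C)[C@H](O[Si](C)(C)C(C)(C)C)[C@@H]12 | intermediate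
16 | (1S,2S,4aR,8aS)-4a-methyl-8-methylidene-2-(propan-2-yl)decahydronaphthalen-1-ol (junenol) | C=C1CCC[C@]2(C)CC[C@@H](C(C)C)[C@H](O)[C@@H]12 | intermediate
17 | (2E)-3-[4-(acetyloxy)phenyl]prop-2-enoic acid | CC(=O)Oc1ccc(/C=C/C(=O)O)cc1 | starting material
18 | (2E)-3-[4-(acetyloxy)phenyl]prop-2-enoic 2,4,6-trichlorobenzoic anhydride, formed in the flask | CC(=O)Oc1ccc(/C=C/C(=O)OC(=O)c2c(Cl)cc(Cl)cc2Cl)cc1 | intermediate
19 | (1S,2S,4aR,8aS)-4a-methyl-8-methylidene-2-(propan-2-yl)decahydronaphthalen-1-yl (2E)-3-[4-(acetyloxy)phenyl]prop-2-enoate | C=C1CCC[C@]2(C)CC[C@@H](C(C)C)[C@H](OC(=O)/C=C/c3ccc(OC(C)=O)cc3)[C@@H]12 | intermediate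
20 | (1S,2S,4aR,8aS)-4a-methyl-8-methylidene-2-(propan-2-yl)decahydronaphthalen-1-yl (2E)-3-(4-hydroxyphenyl)prop-2-enoate | C=C1CCC[C@]2(C)CC[C@@H](C(C)C)[C@H](OC(=O)/C=C/c3ccc(O)cc3)[C@@H]12 | target

Total steps: 11. Longest linear sequence: 11 steps (from 1 and 2 to 20).

**Steps most likely to fail**

Step 6 (proposed new method). What may go wrong: diversion of the C4 cation by hydride shift or by closure onto the enolate, ionisation of the allylic silyl ether, weak facial control at C10, or loss of regiocontrol in the hydrogen transfer of the second ene step. The fallback uses known chemistry, sets out from 3 and comes back at 13. The ene donor is replaced by an allylsilane, so that the first C–C bond is made by an intramolecular Hosomi–Sakurai conjugate addition and the isopropenyl group arises regiospecifically. 3-(Trimethylsilyl)prop-1-yne is methylaluminated (Me3Al, Cp2ZrCl2 cat.) and iodinated to (E)-1-iodo-2-methyl-3-(trimethylsilyl)prop-1-ene F1. F1 is lithiated (t-BuLi), transmetallated (ZnBr2) and added to 3 with the ligand of step 2 to give (5S,6S,7E)-6-hydroxy-8-methyl-5-(propan-2-yl)-9-(trimethylsilyl)non-7-en-2-one F2. Silylation as in step 3 gives (5S,6S,7E)-6-[(tert-butyldimethylsilyl)oxy]-8-methyl-5-(propan-2-yl)-9-(trimethylsilyl)non-7-en-2-one F3. Olefination with 8 as in step 4 gives (2E,6S,7S,8E)-7-[(tert-butyldimethylsilyl)oxy]-N-methoxy-N,3,9-trimethyl-6-(propan-2-yl)-10-(trimethylsilyl)deca-2,8-dienamide F4, and i-Bu2AlH gives (2E,6S,7S,8E)-7-[(tert-butyldimethylsilyl)oxy]-3,9-dimethyl-6-(propan-2-yl)-10-(trimethylsilyl)deca-2,8-dienal F5. TiCl4 in CH2Cl2 at −78 °C should close ring B by attack of C5 on C10 with loss of the silyl group (1,2-addition would need an eight-membered ring). Aqueous work-up gives 12, which is isolated here, and Me2AlCl then effects the type 2 carbonyl-ene closure to 13.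

Step 2. What may go wrong: insufficient facial selectivity of the catalyst-controlled addition against the bias of the α-stereocentre, or intramolecular aldol condensation of the keto aldehyde before addition. The fallback sets C6 by reduction instead of C–C bond formation, sets out from 3 and comes back at 10. Coupling of 3 with 1-bromo-2-methylprop-1-ene under Nozaki–Hiyama–Kishi conditions (CrCl2, NiCl2 cat., DMF), which is selective for the aldehyde, gives the C6-epimeric alcohols (5S)-6-hydroxy-8-methyl-5-(propan-2-yl)non-7-en-2-one F6. MnO2 oxidises the allylic alcohol to the enone (5S)-8-methyl-5-(propan-2-yl)non-7-ene-2,6-dione F7. Olefination of the unhindered methyl ketone with 8 under mild conditions (LiCl, 1,8-diazabicyclo[5.4.0]undec-7-ene, MeCN, to spare the now epimerisable C7) gives (2E,6S)-N-methoxy-N,3,9-trimethyl-7-oxo-6-(propan-2-yl)deca-2,8-dienamide F8. Oxazaborolidine-catalysed borane reduction (CBS reduction), with the catalyst enantiomer chosen for hydride delivery to the Re face of the C6 carbonyl, a sense that is matched with Felkin–Anh control, gives (2E,6S,7S)-7-hydroxy-N-methoxy-N,3,9-trimethyl-6-(propan-2-yl)deca-2,8-dienamide F9. Silylation as in step 3 gives 10.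

Step 10. What may go wrong: slow acylation of the hindered C6 alcohol, with acetyl transfer from the aryl acetate to the alcohol competing under nucleophilic catalysis. The fallback builds the cinnamate on the alcohol, sets out from 16 and comes back at 20, so that 19 is bypassed. Heating 16 with 2,2-dimethyl-1,3-dioxane-4,6-dione in toluene gives the malonic half ester 3-{[(1S,2S,4aR,8aS)-4a-methyl-8-methylidene-2-(propan-2-yl)decahydronaphthalen-1-yl]oxy}-3-oxopropanoic acid F10. A Knoevenagel–Doebner condensation of F10 with 4-hydroxybenzaldehyde (pyridine, piperidine cat., 70 °C) should give 20 directly with the E alkene.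

Further compounds
F1 | step 6 | (E)-1-iodo-2-methyl-3-(trimethylsilyl)prop-1-ene | C[Si](C)(C)C/C(C)=C/I
F2 | step 6 | (5S,6S,7E)-6-hydroxy-8-methyl-5-(propan-2-yl)-9-(trimethylsilyl)non-7-en-2-one | CC(=O)CC[C@@H](C(C)C)[C@H](O)/C=C(\C)C[Si](C)(C)C
F3 | step 6 | (5S,6S,7E)-6-[(tert-butyldimethylsilyl)oxy]-8-methyl-5-(propan-2-yl)-9-(trimethylsilyl)non-7-en-2-one | CC(=O)CC[C@@H](C(C)C)[C@H](O[Si](C)(C)C(C)(C)C)/C=C(\C)C[Si](C)(C)C
F4 | step 6 | (2E,6S,7S,8E)-7-[(tert-butyldimethylsilyl)oxy]-N-methoxy-N,3,9-trimethyl-6-(propan-2-yl)-10-(trimethylsilyl)deca-2,8-dienamide | CON(C)C(=O)/C=C(\C)CC[C@@H](C(C)C)[C@H](O[Si](C)(C)C(C)(C)C)/C=C(\C)C[Si](C)(C)C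
F5 | step 6 | (2E,6S,7S,8E)-7-[(tert-butyldimethylsilyl)oxy]-3,9-dimethyl-6-(propan-2-yl)-10-(trimethylsilyl)deca-2,8-dienal | O=C/C=C(\C)CC[C@@H](C(C)C)[C@H](O[Si](C)(C)C(C)(C)C)/C=C(\C)C[Si](C)(C)C
F6 | step 2 | (5S)-6-hydroxy-8-methyl-5-(propan-2-yl)non-7-en-2-one, C6 epimers | CC(=O)CC[C@@H](C(C)C)C(O)C=C(C)C
F7 | step 2 | (5S)-8-methyl-5-(propan-2-yl)non-7-ene-2,6-dione | CC(=O)CC[C@@H](C(C)C)C(=O)C=C(C)C
F8 | step 2 | (2E,6S)-N-methoxy-N,3,9-trimethyl-7-oxo-6-(propan-2-yl)deca-2,8-dienamide | CON(C)C(=O)/C=C(\C)CC[C@@H](C(C)C)C(=O)C=C(C)C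
F9 | step 2 | (2E,6S,7S)-7-hydroxy-N-methoxy-N,3,9-trimethyl-6-(propan-2-yl)deca-2,8-dienamide | CON(C)C(=O)/C=C(\C)CC[C@@H](C(C)C)[C@H](O)C=C(C)C
F10 | step 10 | 3-{[(1S,2S,4aR,8aS)-4a-methyl-8-methylidene-2-(propan-2-yl)decahydronaphthalen-1-yl]oxy}-3-oxopropanoic acid | C=C1CCC[C@]2(C)CC[C@@H](C(C)C)[C@H](OC(=O)CC(=O)O)[C@@H]12
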